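The data stem from a simulated flask for an exercise; the scatter is artificial.

**Amber's reading.** After 30.0 min, 32.6% of the Z charged stands as L in amber, and the pace of north-east is reckoned here from that reading.

| flask | Z | temperature | remark | time |
|---|---|---|---|---|
| amber | 0.024 M | 95 °C | run made earlier |  |
| blue | 0.026 M | 128 °C | run made earlier |  |
| ochre | 0.037 M | 95 °C | run made earlier |  |
| west | 0.020 M | 80 °C |  | 1.5 h |
| north | 0.020 M | 110 °C |  | 1.5 h |
| north-east | 0.040 M | 95 °C |  | 1.5 h |
| east | 0.030 M | 95 °C |  | 1.5 h |
| south-west | 0.020 M | 140 °C |  | 1.5 h |

- amber (time / min: L / %): 12.0: 16.0; 30.0: 32.6; 60.0: 48.4; 120: 61.3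
- blue (time / min: L / %): 5.00: 34.8; 10.0: 46.0; 15.0: 49.7; 20.0: 49.5; 25.0: 47.1
- ochre (time / min: L / %): 10.0: 20.4; 20.0: 32.8; 40.0: 48.3; 60.0: 57.2; 120: 69.5

(readings scatter by 0.3 percentage points)

* ranking by amount of L, in percent of the Z charged, from high to low, at 1.5 h (west / north / north-east / east / south-west)
* the same order at 5.0 min (west / north / north-east / east / south-west)
* the amount of L, in percent of the Z charged of the flask you put first, at 1.5 h
* the amount of L, in percent of the Z charged of the flask you put last, at 1.5 h

- percentages count the Z that a species holds: one L counts as two
- the numbers in the tables scatter by 0.3 percentage points (one standard deviation)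

**Main step.** Take first the bare step in which two Z join to one L, second order in Z. Let τ be the half-time of the charge: the time in which this step by itself halves the Z of a given flask. The part of Z left after time t is then τ/(τ+t). One reading gives τ = t·z/y, with z the part left and y the part turned, and at one temperature τ varies inversely with the charge. Amber's reading, scaled to the charge of north-east at 95 °C, gives τ = 37.2 min, the half-time of the charge. By this step, north-east keeps 29.3% of its Z at 1.5 h, so 70.7% has been turned.

**Loss of L.** Ochre at 95 °C has τ = 40.2 min. Its readings fall short of the bare step by 2.7 percentage points at 60.0 min and 5.4 points at 120 min, a gap that grows with time. This reckoning takes the mean of the two for the 1.5 h of north-east, which leaves L near 66.6%.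

**Heat.** Blue at 128 °C reads 49.7% at 15.0 min and 47.1% at 25.0 min, a fall that shows much sooner than amber's last reading, which is still rising. This reckoning therefore sets south-west, at 140 °C, first at 5.0 min and past its peak at 1.5 h. At 1.5 h and the shared 95 °C, this reckoning puts north-east above east, since the τ of north-east is shorter.

**Forecast.** The forecast ranks north-east > east > north > west > south-west at 1.5 h and south-west > north > north-east > east > west at 5.0 min, with 66.8% at the top and 1.2% at the bottom. It holds that “L is lost further, roughly first order”.

**Result.** The flasks give north-east > east > north > west > south-west at 1.5 h and south-west > north > north-east > east > west at 5.0 min, with 66.9% at the top and 1.51% at the bottom.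

    2 Z ⇌ L (K = 1800 M⁻¹, k = 0.0140 M⁻¹ s⁻¹, Ea = 71.0 kJ mol⁻¹, ΔH = −16.0 kJ mol⁻¹)
    L → X (k = 7.10 × 10⁻⁵ s⁻¹, Ea = 126 kJ mol⁻¹)
    (constants at 110 °C)

**Rates compared.** In north-east at 1.50 h, L is made 3.95 times faster than it is used up, each step taken net, and its half-life towards X, 14 h, is long against 1.5 h. The way back from L to Z makes no difference to the L of north-east at 1.5 h. At 1.50 h north-east holds 29.4% of its charge as Z, against the 29.3% reckoned from τ. A neighbour flask, north-east with 0.16 M of Z and the same 1.5 h, has τ = 9.30 min, which leaves 9.37% of its charge as Z, and that neighbour holds 9.71%.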